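**Retrosynthetic overview**
- Target ⇐ its 2-O-benzyl ether (neutral hydrogenolysis last) ⇐ the corresponding methyl ester (saponification).
- Key C–C disconnection: ArCH2–C(=O)C11H23, made by a crossed Claisen-type condensation of the laterally lithiated o-toluate (a vinylogous ester enolate) with the Weinreb amide of lauric acid.
- Toluate fragment ⇐ methyl orsellinate by selective 4-O-methylation, then 2-O-benzylation; acyl fragment ⇐ lauroyl chloride.
- Rings: none is formed; the benzene ring is bought intact with methyl orsellinate.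

Assumption: the target SMILES has no stereocentre and no stereogenic double bond, so the compound is achiral and needs no asymmetric step; the stereocentre of transient adduct 7 (racemic) disappears within the same step.

**Route**

Step 1
Reactants: 1 dodecanoyl chloride (lauroyl chloride)
Product: 2 N-methoxy-N-methyldodecanamide
Conditions: MeNH(OMe)·HCl (1.1 equiv), K2CO3 (2.5 equiv), CH2Cl2/H2O 1:1, 0 °C → rt, 2 h
Reagents that add atoms: N,O-dimethylhydroxylamine hydrochloride, CNOC.Cl
Why: Schotten–Baumann N-acylation (nucleophilic acyl substitution) of the hydroxylamine by the acid chloride is fast and clean, with carbonate taking up the HCl; no stereocentre is formed.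

Step 2
Reactants: 3 methyl 2,4-dihydroxy-6-methylbenzoate (methyl orsellinate)
Product: 4 methyl 2-hydroxy-4-methoxy-6-methylbenzoate
Conditions: MeI (1.05 equiv), K2CO3 (1.1 equiv), acetone, 40 °C, 12 h
Reagents that add atoms: iodomethane, CI
Why: Williamson etherification; the 2-OH is hydrogen-bonded to the ester carbonyl and much less nucleophilic, so one equivalent of MeI alkylates the free 4-OH selectively.

Step 3
Reactants: 4 methyl 2-hydroxy-4-methoxy-6-methylbenzoate
Product: 5 methyl 2-(benzyloxy)-4-methoxy-6-methylbenzoate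
Conditions: BnBr (1.3 equiv), K2CO3 (2.0 equiv), Bu4NI (cat.), DMF, 70 °C, 12 h
Reagents that add atoms: benzyl bromide, BrCc1ccccc1
Why: Williamson etherification under more forcing conditions alkylates the chelated phenol; the benzyl ether tolerates LDA and hydroxide and is removed later under neutral conditions.

Step 4
Reactants: 5 methyl 2-(benzyloxy)-4-methoxy-6-methylbenzoate; 2 N-methoxy-N-methyldodecanamide
Product: 8 methyl 2-(benzyloxy)-4-methoxy-6-(2-oxotridecyl)benzoate, via lithiated toluate 6 (not isolated), via tetrahedral lithium adduct 7 (not isolated)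
Conditions: LDA (commercial solution, 2.1 equiv), THF, −78 °C, 20 min; then 2 (1.05 equiv) in THF, −78 °C, 1 h; then 1 M HCl, −78 °C → rt
Reagents that add atoms: none
Why: Lateral lithiation gives the ester-stabilised benzylic anion (a vinylogous ester enolate), and its crossed Claisen-type acylation by the Weinreb amide stops at the chelated tetrahedral adduct, so the ketone appears only on quench and cannot over-add; the di-ortho-substituted ester is shielded from self-condensation, and no lasting stereocentre is formed.

Step 5
Reactants: 8 methyl 2-(benzyloxy)-4-methoxy-6-(2-oxotridecyl)benzoate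
Product: 10 2-(benzyloxy)-4-methoxy-6-(2-oxotridecyl)benzoic acid, via lithium carboxylate 9 (not isolated)
Conditions: LiOH·H2O (4 equiv), THF/H2O 3:1, 40 °C, 8 h; then 1 M HCl, 0 °C, to pH 3, extract without heating
Reagents that add atoms: lithium hydroxide, [Li+].[OH-]
Why: Saponification of the hindered ester is helped by the neighbouring ketone (attack through its hydrate or enolate oxygen, both leading to the same carboxylate); cold acidification gives the open keto acid without dehydration to an isocoumarin.

Step 6
Reactants: 10 2-(benzyloxy)-4-methoxy-6-(2-oxotridecyl)benzoic acid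
Product: 11 2-hydroxy-4-methoxy-6-(2-oxotridecyl)benzoic acid
Conditions: H2 (1 atm), 10% Pd/C, EtOAc, rt, 3 h; filter through Celite, concentrate below 30 °C
Reagents that add atoms: none
Why: Catalytic hydrogenolysis cleaves the aryl benzyl ether under neutral conditions and leaves the aliphatic ketone, the arene and the acid untouched; avoiding acid and heat keeps the product from cyclising to the isocoumarin.

**Compound list**
1 | dodecanoyl chloride (lauroyl chloride) | CCCCCCCCCCCC(=O)Cl | starting material
2 | N-methoxy-N-methyldodecanamide | CCCCCCCCCCCC(=O)N(C)OC | intermediate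
3 | methyl 2,4-dihydroxy-6-methylbenzoate (methyl orsellinate) | COC(=O)c1c(C)cc(O)cc1O | starting material
4 | methyl 2-hydroxy-4-methoxy-6-methylbenzoate | COC(=O)c1c(C)cc(OC)cc1O | intermediate
5 | methyl 2-(benzyloxy)-4-methoxy-6-methylbenzoate | COC(=O)c1c(C)cc(OC)cc1OCc1ccccc1 | intermediate
6 | methyl 2-(benzyloxy)-6-(lithiomethyl)-4-methoxybenzoate (lithiated toluate, not isolated) | COC(=O)c1c(C[Li])cc(OC)cc1OCc1ccccc1 | intermediate
7 | methyl 2-(benzyloxy)-6-[2-(lithiooxy)-2-[methoxy(methyl)amino]tridecyl]-4-methoxybenzoate (racemic tetrahedral adduct, not isolated) | CCCCCCCCCCCC(O[Li])(Cc1cc(OC)cc(OCc2ccccc2)c1C(=O)OC)N(C)OC | intermediate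
8 | methyl 2-(benzyloxy)-4-methoxy-6-(2-oxotridecyl)benzoate | CCCCCCCCCCCC(=O)Cc1cc(OC)cc(OCc2ccccc2)c1C(=O)OC | intermediate
9 | lithium 2-(benzyloxy)-4-methoxy-6-(2-oxotridecyl)benzoate (not isolated) | CCCCCCCCCCCC(=O)Cc1cc(OC)cc(OCc2ccccc2)c1C(=O)[O-].[Li+] | intermediate
10 | 2-(benzyloxy)-4-methoxy-6-(2-oxotridecyl)benzoic acid | CCCCCCCCCCCC(=O)Cc1cc(OC)cc(OCc2ccccc2)c1C(=O)O | intermediate
11 | 2-hydroxy-4-methoxy-6-(2-oxotridecyl)benzoic acid (achiral) | CCCCCCCCCCCC(=O)Cc1cc(OC)cc(O)c1C(=O)O | target

**Totals**
Total step count: 6. Longest linear sequence: 5 steps (3 → 4 → 5 → 8 → 10 → 11); step 1 is a one-step side branch.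

**Three steps most likely to fail**

Step 4 (lateral lithiation and acylation; risks are self-condensation of the lithiated ester and proton transfer from the amide). The fallback sets out from 5 and comes back at 10. The hindered ester is hydrolysed before the C–C bond is made (KOH, DMSO/H2O, 100 °C), giving potassium 2-(benzyloxy)-4-methoxy-6-methylbenzoate F1. Cold acidification gives 2-(benzyloxy)-4-methoxy-6-methylbenzoic acid F2. LDA (2.3 equiv, THF, −78 → 0 °C) converts this into the carboxylate-stabilised dianion lithium 2-(benzyloxy)-6-(lithiomethyl)-4-methoxybenzoate F3. Acylation with 2 at −78 °C gives the dilithium tetrahedral adduct lithium 2-(benzyloxy)-6-[2-(lithiooxy)-2-[methoxy(methyl)amino]tridecyl]-4-methoxybenzoate F4, and a cold 1 M HCl quench delivers keto acid 10 directly. A carboxylate cannot self-condense, and step 5 is no longer needed.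

Step 5 (hydrolysis of a di-ortho-substituted ester next to an enolisable ketone; risks are slow reaction or Dieckmann-type C-acylation to a naphthalenediol). The fallback sets out from 8 and comes back at 11. Hydrogenolysis first (H2, Pd/C, EtOAc, rt) gives methyl 2-hydroxy-4-methoxy-6-(2-oxotridecyl)benzoate F5. Acid-catalysed enol-lactonisation (TsOH cat., toluene, reflux, loss of methanol) then gives 8-hydroxy-6-methoxy-3-undecyl-1H-isochromen-1-one F6. This enol lactone is opened far more easily than the hindered methyl ester and cannot undergo C-acylation; KOH in aqueous EtOH at reflux gives dipotassium 4-methoxy-2-oxido-6-(2-oxotridecyl)benzoate F7, and acidification at 0 °C gives 11.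

Step 2 (mono-methylation; risks are over-methylation or incomplete conversion). The fallback sets out from 3 and comes back at 4. Both phenols are methylated (excess MeI, K2CO3, acetone, reflux) to methyl 2,4-dimethoxy-6-methylbenzoate F8. BCl3 (CH2Cl2, −78 → 0 °C) then cleaves only the ether ortho to the ester through the carbonyl-chelated methyl 2-[(dichloroboranyl)oxy]-4-methoxy-6-methylbenzoate F9, which gives 4 on aqueous work-up.

**Further compounds**
F1 | step 4 | potassium 2-(benzyloxy)-4-methoxy-6-methylbenzoate | Cc1cc(OC)cc(OCc2ccccc2)c1C(=O)[O-].[K+]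
F2 | step 4 | 2-(benzyloxy)-4-methoxy-6-methylbenzoic acid | Cc1cc(OC)cc(OCc2ccccc2)c1C(=O)O
F3 | step 4 | lithium 2-(benzyloxy)-6-(lithiomethyl)-4-methoxybenzoate | [Li]Cc1cc(OC)cc(OCc2ccccc2)c1C(=O)O[Li]
F4 | step 4 | lithium 2-(benzyloxy)-6-[2-(lithiooxy)-2-[methoxy(methyl)amino]tridecyl]-4-methoxybenzoate (racemic) | CCCCCCCCCCCC(O[Li])(Cc1cc(OC)cc(OCc2ccccc2)c1C(=O)O[Li])N(C)OC
F5 | step 5 | methyl 2-hydroxy-4-methoxy-6-(2-oxotridecyl)benzoate | CCCCCCCCCCCC(=O)Cc1cc(OC)cc(O)c1C(=O)OC
F6 | step 5 | 8-hydroxy-6-methoxy-3-undecyl-1H-isochromen-1-one | CCCCCCCCCCCC1=Cc2cc(OC)cc(O)c2C(=O)O1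
F7 | step 5 | dipotassium 4-methoxy-2-oxido-6-(2-oxotridecyl)benzoate | CCCCCCCCCCCC(=O)Cc1cc(OC)cc([O-])c1C(=O)[O-].[K+].[K+]
F8 | step 2 | methyl 2,4-dimethoxy-6-methylbenzoate | COC(=O)c1c(C)cc(OC)cc1OC
F9 | step 2 | methyl 2-[(dichloroboranyl)oxy]-4-methoxy-6-methylbenzoate | COC(=O)c1c(C)cc(OC)cc1OB(Cl)Cl
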